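(All runs stem from a simulated flask on assumed constants, and the scatter is random.)

If the coupling partner is what competes against the loss of starting material, the ways of adding it differ by how much of it stands in the flask on average, so that mean is what we reckon.

| flask | starting material | coupling partner | protic impurity | temperature | remark | time |
|---|---|---|---|---|---|---|
| Thursday's | 0.015 M | 2.5 equiv | 7.5 mM | 20 °C | run made earlier |  |
| Monday's | 0.021 M | 2.5 equiv | 7.5 mM | 31 °C | run made earlier |  |
| Tuesday's | 0.033 M | 2.5 equiv | 7.5 mM | 20 °C | run made earlier |  |
| epsilon | 0.015 M | 2.50 equiv (fed, over 3.0 d) | 7.50 mM | 25 °C | all else is in the flask from the start; the feed brings no volume worth counting | 4.0 d |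
| beta | 0.015 M (fed, over 3.0 d) | 2.50 equiv | 7.50 mM |  | the addition at −5 °C, then warmed to 25 °C; the feed brings no volume worth counting | 4.0 d |
| zeta | 0.015 M | 2.50 equiv (in portions, 3, over 3.0 d) | 7.50 mM | 25 °C | first portion at the start, last at 3.0 d | 4.0 d |
| gamma | 0.015 M (fed, over 3.0 d) | 2.50 equiv | 7.50 mM | 25 °C | all else is in the flask from the start; the feed brings no volume worth counting | 4.0 d |

| Thursday's: time / d | Thursday's: target / % | Monday's: time / d | Monday's: target / % | Tuesday's: time / d | Tuesday's: target / % |
|---|---|---|---|---|---|
| 0.333 | 73.0 | 0.417 | 71.8 | 0.625 | 81.7 |
| 0.833 | 83.0 | 0.833 | 76.3 | 1.67 | 87.9 |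
| 1.67 | 86.2 | 2.08 | 80.7 | 3.00 | 90.1 |
| 4.00 | 88.0 | 5.00 | 77.9 | 5.00 | 88.7 |

(each reading ± 1 percentage point)

- which flask leads in amount of target, in percent of the starting material charged ("all alike" within 1.5 percentage points) (epsilon / beta / zeta / gamma / all alike)
- how much target is there at the end, in percent of the starting material charged: epsilon
- how much target is there at the end, in percent of the starting material charged: beta
- how much target is there at the end, in percent of the starting material charged: zeta
- how much target is there at the end, in percent of the starting material charged: gamma



From the highest readings we read a loss ratio, the charge not found as target divided by the target: 0.136 on Thursday at 20 °C and 0.239 on Monday at 31 °C. Tuesday's, at 0.033 M and the same 20 °C as Thursday's, reads 0.110, so at equal equivalents and temperature these readings show the charge moving it little. Near halfway in temperature, 25 °C takes the geometric mean. Our assumption is that, at fixed charge and temperature, the ratio goes as one over mean [coupling partner]. We replace each curve by its mean, delivered partner less half the charge of starting material as used.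

loss ratio at 25 °C: 0.181

mean [coupling partner], all in at the start: 0.0300 M

The loss constant, a selectivity factor in concentration units, is the loss ratio times that mean:

0.00542 M

target = 1/(1 + loss constant/mean [coupling partner])

Now the settings, one after the other. Feeding the starting material, as in gamma, leaves the mean at 0.0300 M, which gives 84.7% target. Feeding the partner, as in epsilon, delivers half the charge on average, so the mean falls to 0.0112 M and target to 67.4%. Equal portions, as in zeta, taken as evenly spaced, deliver that same half over 3.0 d, so we reckon zeta at the same figure. Beta feeds the starting material as gamma does, so we keep that mean and carry the temperature trend of the ratio, taken from two readings, down to −5 °C, where our extrapolation reads 0.0380 and gives 96.3%, before any loss during the warming. We put beta first.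

The forecast gave 84% for epsilon, 90% for beta, 84% for zeta and 85% for gamma, and it named beta, holding that “feed mode should matter little”. Ours stands 17 percentage points below it on epsilon and on zeta, and 6.3 points above it on beta.

The flasks end at 59.1% for epsilon, 94.0% for beta, 66.0% for zeta and 82.3% for gamma, so beta leads.

    starting material + protic impurity → quenched substrate (k = 0.00200 /M/s, Ea = 60.0 kJ/mol)
    coupling partner + intermediate → target (k = 2.30 /M/s, Ea = 59.0 kJ/mol)
    starting material ⇌ intermediate + leaving ligand, settled at all times (K = 5.40 × 10⁻⁶ M, ΔH = −64.0 kJ/mol)
    starting material + intermediate → side product (k = 0.00130 /M/s, Ea = 70.0 kJ/mol)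
    (constants at 25 °C)

Epsilon holds 40.3% quenched substrate after 4.00 d. Its mean [coupling partner] over the first 3.0 d was 0.0123 M, and the loss constant over that mean gives 69.4% target, against 59.1% in epsilon. For gamma, with a mean [coupling partner] of 0.0315 M over the same 3.0 d, the same reckoning gives 85.3%, and gamma stands at 82.3%.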